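At the time of reading, 2.5 h, the west flask stood at 22.0% of target and 0% of substrate, so 78.0% of the charge showed in neither column, and I asked what could still reach that unseen share.

| setting | west | east | flask |
|---|---|---|---|
| substrate | 0.50 M | 0.50 M | 0.50 M |
| partner | 0.75 M | 0.75 M | 0.750 M |
| protic impurity | 0.10 M | 0.10 M | 0.100 M |
| temperature | 0 °C | −5 °C | 0 °C |
| remark | the very flask that is asked about, followed so far | run made earlier |  |
| time |  |  | 2.5 h |

- west (time / min: target / %, substrate / %): 12.0: 26.5, 0.3; 20.0: 26.3, 0; 30.0: 26.4, 0.3; 50.0: 25.2, 0.3; 90.0: 23.8, 0; 150: 22.0, 0
- east (time / min: target / %, substrate / %): 12.0: 23.2, 1.0; 20.0: 23.0, 0; 30.0: 22.8, 0.2; 50.0: 21.8, 0; 90.0: 20.5, 0.5; 150: 18.5, 0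

(readings scatter by 0.3 percentage points)

- Sunday's: at 2.5 h add partner, 50.0% of the amount charged, then wait 2.5 h
- Wednesday's: at 2.5 h raise the temperature by 10 K, then wait 2.5 h
- Friday's: change nothing and wait 2.5 h more
- Monday's: at 2.5 h take out 90% of the target then present, then wait 2.5 h

- removed target is counted in
- additions bring no volume worth counting

- target, in percent of the substrate first charged, at 2.5 h
- which option adds most target ("none" when 2 percentage points or less is all one gets) (Sunday's / Wednesday's / Friday's / Monday's / none)
- target present, with what was taken out counted in, in percent of the substrate first charged, after Wednesday's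
- target present, with what was taken out counted in, in percent of the substrate first charged, after Friday's

The west plateau of 26.5% on 0.50 M of substrate and 0.750 M of partner gave 0.177, and I carried this number as Y, the yield on partner, moles of target standing per mole of partner charged. I wagered that partner had ended the rise of target and that the unseen share was still waiting for it.

Then I turned the settings one by one. Time came first: the west flask lost 4.4 percentage points between 30.0 min and 150 min, which over Friday's 2.5 h I scaled to a loss of 5.5 points. Temperature came next: the colder east run lost 4.3 points over the same span, about the same, so I expected Wednesday's to lose much as Friday's did. Monday's removal of 90% of the target left 0.55 points of that loss by my reckoning, which stays below the margin. Sunday's adds 0.375 M of partner, which at Y makes 13 points of new target, so after the loss I committed to a net 7.7 points, above the margin.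

The forecast gave 22.1% at the time of reading, 17.3% after Wednesday's, 17.8% after Friday's and none as the best option, arguing that “added partner, heat or removal of target cannot create more target”.

The flask gave 22.0%, then 20.0% after Wednesday's and 18.6% after Friday's, and the changes were 9.1 points for Sunday's, −2 points for Wednesday's, −3.4 points for Friday's and 0.87 points for Monday's, so the best was Sunday's.

    substrate → open intermediate (k = 0.0133 s⁻¹, Ea = 80.0 kJ mol⁻¹)
    partner → second intermediate (k = 0.113 s⁻¹, Ea = 67.0 kJ mol⁻¹)
    open intermediate + second intermediate ⇌ target (K = 47.0 M⁻¹, k = 0.0214 M⁻¹ s⁻¹, Ea = 45.0 kJ mol⁻¹, ΔH = 35.0 kJ mol⁻¹)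
    2 second intermediate → homo product (k = 0.0359 M⁻¹ s⁻¹, Ea = 37.0 kJ mol⁻¹)
    substrate + target → side product (k = 0.00250 M⁻¹ s⁻¹, Ea = 58.0 kJ mol⁻¹)
    partner + protic impurity → quenched reagent (k = 0.0775 M⁻¹ s⁻¹, Ea = 43.0 kJ mol⁻¹)
    (constants at 0 °C)

In this flask half of the turnover of partner into second intermediate up to the time of reading was done by 0.0973 min, earlier than the same mark for substrate into open intermediate at 0.858 min. At 150 min partner stood at 0% of its charge and homo product at 0.296 M, while open intermediate, the resting state of the substrate's material, stood at 76.2% of the substrate charged, within the unseen 78.0% read from the west run. Sunday's partner returned a Y of 0.167 over Friday's, against 0.177 read at the plateau, and a neighbour flask charged with 0.30 M of partner stood at a Y of 0.290 at 150 min, where this flask stood at 0.147.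

The readings were computed from invented constants; the scatter is artificial.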